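(Its constants come from no measurement; no experiment stands behind them.)

Follow the reagent.

all flasks: starting material 0.0020 M; gas 0.55 mM (held); time 30 s

| run | temperature |
|---|---|
| ochre | 130 °C |
| green | 110 °C |
| violet | 150 °C |

- the flask with the highest amount of target, in percent of the starting material charged ("all alike" if they lie within 1.5 percentage points) (ochre / green / violet / all alike)
- final target, as a percentage of the starting material charged, in ochre
- final target, as a percentage of the starting material charged, in green
- final target, as a percentage of the starting material charged, in violet

- percent here means starting material units held: one side product counts as two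
- at the start none of reagent is dissolved
- the list of constants is for 110 °C, to be carried to other temperatures by the activation energies and enthalpies

    starting material + reagent → intermediate A (k1 = 55 L mol⁻¹ s⁻¹, Ea1 = 61.0 kJ mol⁻¹)
    intermediate A → target (k2 = 0.069 s⁻¹, Ea2 = 94.0 kJ mol⁻¹)
    starting material + reagent → intermediate B (k3 = 17 L mol⁻¹ s⁻¹, Ea3 = 41.0 kJ mol⁻¹)
    intermediate B → intermediate A (k4 = 0.20 s⁻¹, Ea4 = 100 kJ mol⁻¹)
    starting material + intermediate B → side product (k5 = 31 L mol⁻¹ s⁻¹, Ea5 = 69.0 kJ mol⁻¹)
    reagent ⇌ dormant form (K6 = 2.2, k6 = 0.024 s⁻¹, Ea6 = 90.0 kJ mol⁻¹, ΔH6 = 19.0 kJ mol⁻¹)
    gas ⇌ reagent, rate k7*(csat - [reagent]) (k7 = 0.057 s⁻¹, csat = 0.55 mM)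
    (constants at 110 °C)

No reagent is dissolved at the start, so it all has to cross from the gas. I kept its ledger for green, whose constants stand as listed. The opening entry was the ceiling, the transfer coefficient times the saturation concentration over the whole time: 0.941 mM in 30 s. That is 47.0% of the charge, less than the starting material, so over 30 s the transfer could not deliver enough reagent for the whole charge, though the gas is held and the reagent has no fixed amount. No activation energy is listed for the transfer, so I held the same ceiling over ochre and violet.

Dissolved reagent is consumed by the two steps from starting material, at a first-order rate of 0.144 s⁻¹ with the full charge present. Setting supply equal to loss, as in a steady-state treatment, gave 0.156 mM. This steady free reagent, the supply divided by the sum of transfer coefficient and consumption rate, filled the next entries. With c(reagent) at that level, the transfer fell short of its ceiling by 0.267 mM, and 0.156 mM stayed in solution. The dormant form took 0.112 mM, which I reckoned on the forward step alone. The books closed with 0.406 mM passing into starting material, or 20.3% of the charge. Intermediate A lasts 14.5 s in green, shorter than the run but not by much, so I delayed target by that lifetime and committed to 10.5%. I took no figure to the hotter flasks. I noted only that step two speeds up 16 times from green to violet, so target there should trail less.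

The forecast gave 23% for ochre, 11% for green and 29% for violet, with violet ahead, since “heat clears it quickly and favours the route to target”.

The flasks gave 25.6% in ochre, 11.8% in green and 32.7% in violet, so violet led, with target there still below the ceiling's share. Green held 1.64 × 10⁻⁴ M of free reagent at 30.0 s, against my 0.156 mM. Green read at 80 s is the neighbour, and its ceiling of 2.51 mM stands above the charge. The same 0.156 mM leaves 1.34 mM for starting material, which is 67.1% of the charge, and the delay makes that 54.9% target. That flask held 2.42 × 10⁻⁴ M of free reagent, 35.6% of starting material and 49.2% of target.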